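In a stirred, isothermal vessel, electrophile was fed at a steady rate into free base with the gas held, and electrophile turned into target.

| flask | electrophile | free base | gas | remark | time |
|---|---|---|---|---|---|
| red | 0.050 M (fed, over 5.0 min) | 0.42 equiv | 2.9 mM (held) | run made earlier |  |
| blue | 0.050 M (fed, over 5.0 min) | 0.58 equiv | 2.9 mM (held) | run made earlier |  |
| north | 0.050 M (fed, over 5.0 min) | 0.300 equiv | 2.9 mM (held) |  | 40 min |
| south-east | 0.050 M (fed, over 5.0 min) | 0.510 equiv | 2.9 mM (held) |  | 40 min |
| north-west | 0.050 M (fed, over 5.0 min) | 0.390 equiv | 2.9 mM (held) |  | 40 min |

- red (time / min: electrophile / %, target / %): 1.50: 28.9, 0.4; 3.00: 59.4, 0.3; 6.00: 95.6, 4.1; 10.0: 92.1, 8.4; 20.0: 82.0, 17.7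
- blue (time / min: electrophile / %, target / %): 1.50: 29.6, 0; 3.00: 58.4, 0.4; 6.00: 95.5, 5.0; 10.0: 90.9, 8.3; 20.0: 81.8, 18.1

(scatter of a reading: 0.5 percentage points)

- the earlier runs were read with a standard deviation of 0.5 percentage points
- at the start none of the gas is in solution
- percentages count the whole charge, also what has not yet gone in

* part of the electrophile that has reacted at the end, north
* part of the electrophile that has reacted at the end, south-east
* part of the electrophile that has reacted at the end, north-west
* what raising the equivalents of free base from its lowest to its highest value here does to the part of the electrophile that has reacted (changes below 5 percentage points count as none) (it rises / no change / it falls)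

**Step one.** During the feed, electrophile simply followed the pump at 0.200 min⁻¹ of the charge. In the red run at 3.00 min, c(electrophile) read 59.4 % and target read 0.3 %.

**Step two.** After the feed, electrophile lost reappeared as target: at 20.0 min in the red run the two summed to 99.7 %. So I treated the loss as one step.

**Step three.** I described that step by a pseudo-first-order constant, k, the share of the standing electrophile that reacts per minute. It is the logarithm of the ratio of two electrophile readings, divided by the time between them. From 6.00 min to 20.0 min I read 0.0110 min⁻¹ at 0.42 equiv and 0.0111 min⁻¹ at 0.58 equiv. Within the scatter of 0.5 percentage points I saw no effect of free base, and I took the mean, 0.0110 min⁻¹.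

**Step four.** I joined the two ends by letting the charge enter, on average, at the middle of the feed, 2.50 min. The electrophile left is then the exponential of minus k times the time since that moment. This gave 92.1 % at 10.0 min, a time not used for k, against the readings of 92.1 % in the red run and 90.9 % in the blue run.

**Step five.** At 40 min my reckoning gave 33.8 % reacted. I took that figure for north, south-east and north-west, and so no change. This was an assumption: target had reached 17.7 % in the red run and 18.1 % in the blue run, so neither run tested a cap by free base.

**Forecast.** The forecast differed from my reckoning, with 29.8 % for north, 37.2 % for south-east, 36.6 % for north-west and "it rises", on the ground "I assume free base is consumed 1:1".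

**Result.** The flasks gave 34.7 % for north, 35.1 % for south-east and 34.9 % for north-west, a change of 0.37 points across the range: no change.

    electrophile + nucleophile ⇌ acid set free + target (K = 18.0, k = 0.0930 L mol⁻¹ s⁻¹)
    nucleophile + acid set free ⇌ protonated nucleophile, settled at all times (K = 8800 L mol⁻¹)
    acid set free + free base ⇌ salt of the base, settled at all times (K = 320 L mol⁻¹)
    gas ⇌ nucleophile, rate k4*(csat - [nucleophile]) (kL = 0.0160 s⁻¹)
    free base ⇌ dormant form (K = 7.60, k = 6.20 × 10⁻⁵ s⁻¹)

My 33.8 % fell 1.3 points short of south-east. In north at 40.0 min, protonated nucleophile stood at 0.0141 M against 0.00253 M of salt of the base, and 70.7 % of the free base was still free. The level in north came in part from how slow the way of gas across to nucleophile is, acting together with the time of reading. From 34.7 %, north reached 45.3 % with that way made fast, and 96.6 % when read at 400 min.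

For south-east read at 2.5 h, the same k gave 80.3 % reacted. The computed flask gave 84.0 %.

All runs come from a simulation with made-up constants, noise included.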